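**Plan**
- Retrosynthetic cuts: the enol ether C=CH2 (back to a δ-lactone C=O); the lactone O–CMe2 and C–Br bonds (bromolactonisation of a prenylated α-hydroxy acid); the CH2–CH=CMe2 bond and the C–O bond at the carbinol carbon (epoxide of a 2-substituted allylic alcohol); last, the cyclohexane at CH2–CH2 and at CHBr–C(Cl)CH3, giving an (E)-1-bromo-3-alkylbuta-1,3-diene and 2-chloroacrolein.
- Enabling feature: in the carbocycle (ring A) the C(Cl)(CH3) carbon is vicinal to CHBr and 1,4 to the CH that bears the side chain. This is the ortho/para pattern of a [4+2] adduct, so both halogens can come in on diene and dienophile.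
- Forward order: bromodiene (2 steps) → Diels–Alder builds ring A → alkene saturation and CHO → CH3 → side chain to allylic alcohol → epoxy acid → prenylated hydroxy acid → bromolactone (ring B) → lactone methylenation.
- Stereochemistry: C–Cl (catalyst face control) and C–Br (endo mode, E-alkene) come from the cycloaddition, which gives the trans-bromochloride isomer that BrCl addition to a cyclohexene would not give. The ring CH comes from hydrogenation anti to Br, the carbinol from Sharpless epoxidation (L-(+)-tartrate), and the pyran CHBr from a chair-like bromolactonisation.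

Key step: step 3

Remark: 2-chloroacrolein (4) is taken as purchasable; otherwise it is made in one operation from acrolein (Cl2, then loss of HCl).

Step 1
Reactants: 1 4-[(tert-butyldimethylsilyl)oxy]butanal
Product: 2 4-[(tert-butyldimethylsilyl)oxy]-2-methylidenebutanal
Conditions: 37 % aq. HCHO, pyrrolidine (10 mol %), EtCO2H (10 mol %), i-PrOH, 45 °C
Reagents that add atoms: formaldehyde, C=O
Why: Amine-catalysed Mannich condensation–elimination (α-methylenation of an aldehyde) should give the 2-substituted acrolein; no stereocentre is formed.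

Step 2
Reactants: 2 4-[(tert-butyldimethylsilyl)oxy]-2-methylidenebutanal
Product: 3 tert-butyl{[(4E)-5-bromo-3-methylidenepent-4-en-1-yl]oxy}dimethylsilane
Conditions: CHBr3, CrBr2 (divalent chromium, 6 equiv), THF, 0 °C to rt
Reagents that add atoms: bromoform, BrC(Br)Br
Why: Takai olefination, in which the gem-dichromium carbenoid adds to the enal and eliminates to the (E)-bromoalkene; the bromide salt of chromium avoids Br/Cl scrambling.

Step 3
Reactants: 3 tert-butyl{[(4E)-5-bromo-3-methylidenepent-4-en-1-yl]oxy}dimethylsilane; 4 2-chloroprop-2-enal (2-chloroacrolein)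
Product: 5 (1R,2S)-2-bromo-4-{2-[(tert-butyldimethylsilyl)oxy]ethyl}-1-chlorocyclohex-3-ene-1-carbaldehyde
Conditions: (4R)-2-butyl-4-(1H-indol-3-ylmethyl)-3-(4-methylphenyl)sulfonyl-1,3,2-oxazaborolidin-5-one (10 mol %, from N-tosyl-(R)-tryptophan and BuB(OH)2), CH2Cl2, −78 to −40 °C
Reagents that add atoms: none
Why: Coordination of the formyl oxygen to boron lowers the LUMO of 2-chloroacrolein, and a concerted, asynchronous, suprafacial [4+2] cycloaddition with the s-cis diene forms the CH2–CH2 bond and the CHBr–C(Cl) bond in one operation. The closest known reaction type is the oxazaborolidine-catalysed Diels–Alder reaction of 2-bromo- and 2-chloroacrolein with cyclopentadiene, isoprene and other 2-substituted butadienes; ring A is closed as a six-membered carbocycle by this intermolecular cycloaddition (both new σ-bonds are ring bonds, no tether). The quaternary C(Cl)(CHO) centre is set by the catalyst, whose indole shields one face of the bound s-cis enal so that the diene adds to the Si face of C-2 (Cl > CHO > CH2); the catalyst is the antipode of the one that turns cyclopentadiene and 2-bromoacrolein into the (2R)-aldehyde. The CHBr centre is set relative to it by the (E)-geometry of the bromoalkene together with the endo position of the formyl group usual for α-substituted acroleins with open-chain dienes, which places Br cis to CHO and therefore trans to Cl. The step needs regio-, endo- and facial selectivity and enough reactivity from a bromine-deactivated diene: the 3-alkyl group (para rule) and the 1-bromo group (ortho rule) point to the same regioisomer, the 3-substituent raises the s-cis population and the HOMO, and the dienophile is doubly activated by Cl and the bound CHO. The adduct already holds the trans bromochloride in the arrangement that anti addition of BrCl to the corresponding methylcyclohexene (trans-diaxial opening) would not deliver.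

Step 4
Reactants: 5 (1R,2S)-2-bromo-4-{2-[(tert-butyldimethylsilyl)oxy]ethyl}-1-chlorocyclohex-3-ene-1-carbaldehyde
Product: 6 (1R,2S,4R)-2-bromo-4-{2-[(tert-butyldimethylsilyl)oxy]ethyl}-1-chlorocyclohexane-1-carbaldehyde
Conditions: H2 (1 atm), 5 % Rh/Al2O3, EtOAc, 0 °C to rt
Reagents that add atoms: none
Why: Heterogeneous catalytic syn-hydrogenation (rhodium on alumina is slow to cleave allylic C–Br bonds and to reduce aldehydes) should occur on the face anti to bromine, because the bromine face carries a pseudo-axial group in both half-chairs (Br at the allylic carbon, or CHO at the quaternary carbon) while the opposite face is free in the half-chair with equatorial halogens; this sets the ring CH with the side chain cis to Br.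

Step 5
Reactants: 6 (1R,2S,4R)-2-bromo-4-{2-[(tert-butyldimethylsilyl)oxy]ethyl}-1-chlorocyclohexane-1-carbaldehyde
Product: 7 [(1R,2S,4R)-2-bromo-4-{2-[(tert-butyldimethylsilyl)oxy]ethyl}-1-chlorocyclohexyl]methanol
Conditions: NaBH4, THF/MeOH, −20 °C
Reagents that add atoms: none
Why: Chemoselective borohydride reduction of the aldehyde at low temperature leaves the halides and the silyl ether alone; no stereocentre is formed or touched.

Step 6
Reactants: 7 [(1R,2S,4R)-2-bromo-4-{2-[(tert-butyldimethylsilyl)oxy]ethyl}-1-chlorocyclohexyl]methanol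
Product: 9 tert-butyl{2-[(1R,3S,4S)-3-bromo-4-chloro-4-methylcyclohexyl]ethoxy}dimethylsilane, via primary triflate 8 (not isolated)
Conditions: Tf2O, pyridine, CH2Cl2, −78 °C; then LiEt3BH, THF, −78 to 0 °C
Reagents that add atoms: none
Why: Triflation followed by SN2 hydride displacement (Super-Hydride reduction of a primary sulfonate) turns CH2OH into CH3; the hindered secondary bromide and the tertiary chloride are far slower electrophiles, and no stereocentre is affected.

Step 7
Reactants: 9 tert-butyl{2-[(1R,3S,4S)-3-bromo-4-chloro-4-methylcyclohexyl]ethoxy}dimethylsilane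
Product: 10 2-[(1R,3S,4S)-3-bromo-4-chloro-4-methylcyclohexyl]ethan-1-ol
Conditions: HF·pyridine, THF, 0 °C to rt
Reagents that add atoms: none
Why: Fluoride-driven cleavage of the primary silyl ether under weakly acidic conditions avoids base-induced loss of HBr or HCl.

Step 8
Reactants: 10 2-[(1R,3S,4S)-3-bromo-4-chloro-4-methylcyclohexyl]ethan-1-ol
Product: 11 2-[(1R,3S,4S)-3-bromo-4-chloro-4-methylcyclohexyl]acetaldehyde
Conditions: Dess–Martin periodinane, CH2Cl2, rt
Reagents that add atoms: none
Why: Dess–Martin oxidation of the primary alcohol stops at the aldehyde under neutral conditions; the ring stereocentres are not adjacent to the carbonyl group and cannot epimerise.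

Step 9
Reactants: 11 2-[(1R,3S,4S)-3-bromo-4-chloro-4-methylcyclohexyl]acetaldehyde
Product: 13 2-[(1S,3S,4S)-3-bromo-4-chloro-4-methylcyclohexyl]prop-2-en-1-ol, via 2-substituted acrolein 12 (not isolated)
Conditions: Me2N=CH2 I (dimethylmethylideneammonium iodide), Et3N, CH2Cl2, rt; then NaBH4, CeCl3·7H2O, MeOH, 0 °C
Reagents that add atoms: dimethylmethylideneammonium iodide (Eschenmoser's salt), C=[N+](C)C.[I-]
Why: Mannich addition–elimination (α-methylenation) followed at once by Luche 1,2-reduction gives the allylic alcohol; reducing the enal without isolation keeps the alkene from moving into conjugation across the ring CH, and no new stereocentre is formed.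

Step 10
Reactants: 13 2-[(1S,3S,4S)-3-bromo-4-chloro-4-methylcyclohexyl]prop-2-en-1-ol
Product: 14 {(2S)-2-[(1S,3S,4S)-3-bromo-4-chloro-4-methylcyclohexyl]oxiran-2-yl}methanol
Conditions: Ti(OiPr)4 (10 mol %), L-(+)-diethyl tartrate (12 mol %), t-BuOOH, 4 Å molecular sieves, CH2Cl2, −20 °C
Reagents that add atoms: tert-butyl hydroperoxide, CC(C)(C)OO
Why: Sharpless asymmetric epoxidation of a 2-substituted allylic alcohol; the L-(+)-tartrate sets the quaternary epoxide carbon as (2S) by reagent control, as it does for other primary allylic alcohols, independently of the remote ring stereocentres.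

Step 11
Reactants: 14 {(2S)-2-[(1S,3S,4S)-3-bromo-4-chloro-4-methylcyclohexyl]oxiran-2-yl}methanol
Product: 15 (2R)-2-[(1S,3S,4S)-3-bromo-4-chloro-4-methylcyclohexyl]oxirane-2-carboxylic acid
Conditions: RuCl3·xH2O (2 mol %), NaIO4, MeCN/EtOAc/H2O, 0 °C to rt
Reagents that add atoms: water, O
Why: Ruthenium tetroxide oxidation (RuCl3/NaIO4) of a 2,3-epoxy alcohol to the glycidic acid is an established use of these conditions; it is done before any alkene is present, and the quaternary epoxide carbon keeps its configuration (the descriptor changes only through priorities).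

Step 12
Reactants: 15 (2R)-2-[(1S,3S,4S)-3-bromo-4-chloro-4-methylcyclohexyl]oxirane-2-carboxylic acid; 16 (2-methylprop-1-en-1-yl)magnesium bromide
Product: 17 (2S)-2-[(1S,3S,4S)-3-bromo-4-chloro-4-methylcyclohexyl]-2-hydroxy-5-methylhex-4-enoic acid
Conditions: 16 (3.5 equiv), CuI (10 mol %), THF, −40 to 0 °C; then aq. citric acid
Reagents that add atoms: none
Why: Copper-catalysed Grignard opening of the glycidic acid salt by SN2 attack at the unsubstituted CH2 terminus (the known route from glycidic acids to α-hydroxy acids) installs the prenyl unit without touching the carbinol carbon.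

Step 13
Reactants: 17 (2S)-2-[(1S,3S,4S)-3-bromo-4-chloro-4-methylcyclohexyl]-2-hydroxy-5-methylhex-4-enoic acid
Product: 18 (3S,5R)-5-bromo-3-[(1S,3S,4S)-3-bromo-4-chloro-4-methylcyclohexyl]-3-hydroxy-6,6-dimethyloxan-2-one
Conditions: N-bromosuccinimide, MeCN, −20 °C, dark
Reagents that add atoms: N-bromosuccinimide, O=C1CCC(=O)N1Br
Why: Bromolactonisation in which the bromonium ion of the trisubstituted alkene is opened at the CMe2 carbon by the carboxyl oxygen (Markovnikov, 6-endo); anti addition places Br equatorial in a chair-like transition state whose bulky cyclohexyl group is also equatorial, so the new CHBr centre should form cis to the cyclohexyl group (1,3-induction from the carbinol carbon).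

Step 14
Reactants: 18 (3S,5R)-5-bromo-3-[(1S,3S,4S)-3-bromo-4-chloro-4-methylcyclohexyl]-3-hydroxy-6,6-dimethyloxan-2-one
Product: 19 (3S,5R)-5-bromo-3-[(1S,3S,4S)-3-bromo-4-chloro-4-methylcyclohexyl]-6,6-dimethyl-3-[(trimethylsilyl)oxy]oxan-2-one
Conditions: TMSOTf, 2,6-lutidine, CH2Cl2, −78 to 0 °C
Reagents that add atoms: trimethylsilyl trifluoromethanesulfonate, C[Si](C)(C)OS(=O)(=O)C(F)(F)F
Why: Silylation of the tertiary alcohol with a silyl triflate and a hindered base masks the acidic OH before the titanium reagent is used.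

Step 15
Reactants: 19 (3S,5R)-5-bromo-3-[(1S,3S,4S)-3-bromo-4-chloro-4-methylcyclohexyl]-6,6-dimethyl-3-[(trimethylsilyl)oxy]oxan-2-one
Product: 21 (3S,5R)-5-bromo-3-[(1S,3S,4S)-3-bromo-4-chloro-4-methylcyclohexyl]-6,6-dimethyl-2-methylideneoxan-3-ol, via silylated enol ether 20 (not isolated)
Conditions: Cp2TiMe2, toluene/THF, 65 °C, dark; then K2CO3 (cat.), MeOH, 0 °C
Reagents that add atoms: dimethyltitanocene, C[Ti](C)(C1C=CC=C1)C1C=CC=C1
Why: Petasis methylenation (Cp2Ti=CH2 formed on heating, [2+2] with the lactone carbonyl, cycloreversion) converts the lactone into the exocyclic enol ether as in exo-glycal syntheses; the neutral reagent spares the alkyl halides, and basic methanolysis of the silyl ether leaves the acid-labile product and all stereocentres intact.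

**Compound list**
1 | 4-[(tert-butyldimethylsilyl)oxy]butanal | O=CCCCO[Si](C)(C)C(C)(C)C | starting material
2 | 4-[(tert-butyldimethylsilyl)oxy]-2-methylidenebutanal | C=C(C=O)CCO[Si](C)(C)C(C)(C)C | intermediate
3 | tert-butyl{[(4E)-5-bromo-3-methylidenepent-4-en-1-yl]oxy}dimethylsilane | Br/C=C/C(=C)CCO[Si](C)(C)C(C)(C)C | intermediate
4 | 2-chloroprop-2-enal (2-chloroacrolein) | C=C(Cl)C=O | starting material
5 | (1R,2S)-2-bromo-4-{2-[(tert-butyldimethylsilyl)oxy]ethyl}-1-chlorocyclohex-3-ene-1-carbaldehyde | O=C[C@]1(Cl)CCC(CCO[Si](C)(C)C(C)(C)C)=C[C@@H]1Br | intermediate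
6 | (1R,2S,4R)-2-bromo-4-{2-[(tert-butyldimethylsilyl)oxy]ethyl}-1-chlorocyclohexane-1-carbaldehyde | CC(C)(C)[Si](C)(C)OCC[C@H]1CC[C@](C=O)(Cl)[C@@H](Br)C1 | intermediate
7 | [(1R,2S,4R)-2-bromo-4-{2-[(tert-butyldimethylsilyl)oxy]ethyl}-1-chlorocyclohexyl]methanol | CC(C)(C)[Si](C)(C)OCC[C@H]1CC[C@](CO)(Cl)[C@@H](Br)C1 | intermediate
8 | [(1R,2S,4R)-2-bromo-4-{2-[(tert-butyldimethylsilyl)oxy]ethyl}-1-chlorocyclohexyl]methyl trifluoromethanesulfonate | CC(C)(C)[Si](C)(C)OCC[C@H]1CC[C@](COS(=O)(=O)C(F)(F)F)(Cl)[C@@H](Br)C1 | intermediate (not isolated)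
9 | tert-butyl{2-[(1R,3S,4S)-3-bromo-4-chloro-4-methylcyclohexyl]ethoxy}dimethylsilane | CC(C)(C)[Si](C)(C)OCC[C@H]1CC[C@](C)(Cl)[C@@H](Br)C1 | intermediate
10 | 2-[(1R,3S,4S)-3-bromo-4-chloro-4-methylcyclohexyl]ethan-1-ol | OCC[C@H]1CC[C@](C)(Cl)[C@@H](Br)C1 | intermediate
11 | 2-[(1R,3S,4S)-3-bromo-4-chloro-4-methylcyclohexyl]acetaldehyde | O=CC[C@H]1CC[C@](C)(Cl)[C@@H](Br)C1 | intermediate
12 | 2-[(1S,3S,4S)-3-bromo-4-chloro-4-methylcyclohexyl]prop-2-enal | C=C(C=O)[C@H]1CC[C@](C)(Cl)[C@@H](Br)C1 | intermediate (not isolated)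
13 | 2-[(1S,3S,4S)-3-bromo-4-chloro-4-methylcyclohexyl]prop-2-en-1-ol | C=C(CO)[C@H]1CC[C@](C)(Cl)[C@@H](Br)C1 | intermediate
14 | {(2S)-2-[(1S,3S,4S)-3-bromo-4-chloro-4-methylcyclohexyl]oxiran-2-yl}methanol | OC[C@]1(CO1)[C@H]2CC[C@](C)(Cl)[C@@H](Br)C2 | intermediate
15 | (2R)-2-[(1S,3S,4S)-3-bromo-4-chloro-4-methylcyclohexyl]oxirane-2-carboxylic acid | OC(=O)[C@]1(CO1)[C@H]2CC[C@](C)(Cl)[C@@H](Br)C2 | intermediate
16 | (2-methylprop-1-en-1-yl)magnesium bromide | CC(C)=C[Mg]Br | starting material
17 | (2S)-2-[(1S,3S,4S)-3-bromo-4-chloro-4-methylcyclohexyl]-2-hydroxy-5-methylhex-4-enoic acid | OC(=O)[C@](O)(CC=C(C)C)[C@H]1CC[C@](C)(Cl)[C@@H](Br)C1 | intermediate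
18 | (3S,5R)-5-bromo-3-[(1S,3S,4S)-3-bromo-4-chloro-4-methylcyclohexyl]-3-hydroxy-6,6-dimethyloxan-2-one | O=C1OC(C)(C)[C@H](Br)C[C@]1(O)[C@H]1CC[C@](C)(Cl)[C@@H](Br)C1 | intermediate
19 | (3S,5R)-5-bromo-3-[(1S,3S,4S)-3-bromo-4-chloro-4-methylcyclohexyl]-6,6-dimethyl-3-[(trimethylsilyl)oxy]oxan-2-one | O=C1OC(C)(C)[C@H](Br)C[C@]1(O[Si](C)(C)C)[C@H]1CC[C@](C)(Cl)[C@@H](Br)C1 | intermediate
20 | {[(3S,5R)-5-bromo-3-[(1S,3S,4S)-3-bromo-4-chloro-4-methylcyclohexyl]-6,6-dimethyl-2-methylideneoxan-3-yl]oxy}trimethylsilane | C=C1OC(C)(C)[C@H](Br)C[C@]1(O[Si](C)(C)C)[C@H]1CC[C@](C)(Cl)[C@@H](Br)C1 | intermediate (not isolated)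
21 | (3S,5R)-5-bromo-3-[(1S,3S,4S)-3-bromo-4-chloro-4-methylcyclohexyl]-6,6-dimethyl-2-methylideneoxan-3-ol | C=C1OC(C)(C)[C@H](Br)C[C@]1(O)[C@H]1CC[C@](C)(Cl)[C@@H](Br)C1 | target

Total step count: 15. Longest linear sequence: 15 steps (1 to 21).

**Steps most likely to fail**

Step 3. The bromine-deactivated diene may add too slowly, and the warming then needed may erode enantiofacial control by the catalyst. The fallback replaces asymmetric catalysis by resolution. It sets out from 3 and 4: the cycloaddition is driven with an achiral Lewis acid (Me2AlCl, CH2Cl2, −78 °C, or 12 kbar without promoter) to the racemic endo adduct, that is 5 together with its mirror-image aldehyde F1. Steps 4 and 5 on the racemate should give 6 and 7 accompanied by the saturated mirror-image aldehyde F2 and the mirror-image alcohol F3. Esterification with (2S)-2-methoxy-2-phenylacetic acid (DCC, DMAP, CH2Cl2) should give the mandelate ester F4 (from 7) and the diastereomeric mandelate ester F5 (from F3), to be separated by chromatography. i-Bu2AlH (CH2Cl2, −78 °C) then releases 7 from F4, and the route is rejoined at 7.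

Step 4. The metal surface may hydrogenolyse the allylic C–Br bond, and discrimination between the two alkene faces may be incomplete. The fallback sets out again from 5 and replaces surface catalysis by metal-free diimide reduction (2-nitrobenzenesulfonylhydrazide, Et3N, CH2Cl2, rt, repeated charges). This is a concerted syn transfer of H2 that cannot cleave carbon–halogen bonds and that approaches the same less hindered face. It comes back to the route at 6 and forms no compound outside the list (F0).

Step 13. The free tertiary hydroxyl may capture the bromonium ion (5-endo etherification), and its hydrogen bond to the carboxyl group may erode the 1,3-diastereocontrol. The fallback masks the hydroxyl before cyclisation and sets out from 17. TMSCl and imidazole (DMF, 0 °C) should give the bis-silylated hydroxy ester F6, whose silyl ester is hydrolysed on brief aqueous work-up to the silyloxy acid F7. N-Bromosuccinimide (MeCN, −20 °C) should then cyclise F7 through the carboxyl group alone, in a chair with the cyclohexyl group equatorial, to give 19 directly. The route is rejoined at 19, and steps 13 and 14 merge.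

**Further compounds**
F1 | step 3 | (1S,2R)-2-bromo-4-{2-[(tert-butyldimethylsilyl)oxy]ethyl}-1-chlorocyclohex-3-ene-1-carbaldehyde | O=C[C@@]1(Cl)CCC(CCO[Si](C)(C)C(C)(C)C)=C[C@H]1Br
F2 | step 3 | (1S,2R,4S)-2-bromo-4-{2-[(tert-butyldimethylsilyl)oxy]ethyl}-1-chlorocyclohexane-1-carbaldehyde | CC(C)(C)[Si](C)(C)OCC[C@@H]1CC[C@@](C=O)(Cl)[C@H](Br)C1
F3 | step 3 | [(1S,2R,4S)-2-bromo-4-{2-[(tert-butyldimethylsilyl)oxy]ethyl}-1-chlorocyclohexyl]methanol | CC(C)(C)[Si](C)(C)OCC[C@@H]1CC[C@@](CO)(Cl)[C@H](Br)C1
F4 | step 3 | [(1R,2S,4R)-2-bromo-4-{2-[(tert-butyldimethylsilyl)oxy]ethyl}-1-chlorocyclohexyl]methyl (2S)-2-methoxy-2-phenylacetate | CC(C)(C)[Si](C)(C)OCC[C@H]1CC[C@](COC(=O)[C@@H](OC)c2ccccc2)(Cl)[C@@H](Br)C1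
F5 | step 3 | [(1S,2R,4S)-2-bromo-4-{2-[(tert-butyldimethylsilyl)oxy]ethyl}-1-chlorocyclohexyl]methyl (2S)-2-methoxy-2-phenylacetate | CC(C)(C)[Si](C)(C)OCC[C@@H]1CC[C@@](COC(=O)[C@@H](OC)c2ccccc2)(Cl)[C@H](Br)C1
F0 | step 4 | none | none
F6 | step 13 | trimethylsilyl (2S)-2-[(1S,3S,4S)-3-bromo-4-chloro-4-methylcyclohexyl]-5-methyl-2-[(trimethylsilyl)oxy]hex-4-enoate | C[Si](C)(C)OC(=O)[C@](O[Si](C)(C)C)(CC=C(C)C)[C@H]1CC[C@](C)(Cl)[C@@H](Br)C1
F7 | step 13 | (2S)-2-[(1S,3S,4S)-3-bromo-4-chloro-4-methylcyclohexyl]-5-methyl-2-[(trimethylsilyl)oxy]hex-4-enoic acid | OC(=O)[C@](O[Si](C)(C)C)(CC=C(C)C)[C@H]1CC[C@](C)(Cl)[C@@H](Br)C1
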